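Two end amounts are asked, and which of the two flasks leads.

| setting | maple | alder | oak | epsilon | gamma |
|---|---|---|---|---|---|
| starting material | 0.80 M | 0.80 M | 0.80 M | 0.80 M | 0.80 M |
| partner | 1.6 M | 1.6 M | 1.6 M | 1.60 M | 1.60 M |
| free catalyst | 1.1 mM | 1.8 mM | 0.80 mM | 0.80 mM | 0.80 mM |
| second catalyst | 0.96 mM | 0.96 mM | 1.4 mM | 0.96 mM | 0.96 mM |
| temperature | 70 °C | 82 °C | 70 °C | 75 °C | 90 °C |
| remark | run made earlier | run made earlier | run made earlier |  |  |
| time |  |  |  | 50 min | 50 min |

| run | time / min | target / % |
|---|---|---|
| maple | 3.00 | 1.2 |
| maple | 8.00 | 5.3 |
| maple | 15.0 | 12.6 |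
| maple | 40.0 | 37.2 |
| alder | 5.00 | 7.9 |
| alder | 15.0 | 29.9 |
| alder | 25.0 | 43.9 |
| alder | 40.0 | 56.9 |
| oak | 10.0 | 6.9 |
| oak | 20.0 | 19.3 |
| oak | 30.0 | 30.1 |
| oak | 40.0 | 38.4 |

(each reading ± 0.5 percentage points)



* which flask leads in amount of target, in percent of the starting material charged ("all alike" within 1.5 percentage points) (epsilon / gamma / all alike)
* how much target is there at the end, in percent of the starting material charged: epsilon
* how much target is there at the end, in percent of the starting material charged: gamma

From its first two readings to its last two, alder's pace of target formation falls by the factor 2.54, which gives 24.2 min. I call this τ, the tail time: the time in which the late pace falls by the factor e. It is a reading and carries the scatter.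

Maple has epsilon's second catalyst, so I let it stand in for epsilon over the last 10.0 min. In one extreme maple stops at its last reading, 37.2%. In the other its late pace holds, giving 47.0%. A pace fading with τ lies between them, at 45.3%, and that is my figure for epsilon. The same reckoning on alder gives 64.0%. But gamma carries 0.80 mM of free catalyst against alder's 1.8 mM, so I hold that figure loosely for gamma and leave the lead open.

The forecast says 42% for epsilon, less than my figure, and 45% for gamma, with gamma ahead, and it reads alder's tail as “catalyst death with a high activation energy”.

The flasks give 41.7% for epsilon and 42.7% for gamma, a gap inside the margin, so the answer is all alike.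

    starting material + free catalyst → free catalyst + intermediate (k = 2.10 L mol⁻¹ s⁻¹, Ea = 49.0 kJ mol⁻¹)
    partner + second catalyst + intermediate → second catalyst + target (k = 0.950 L² mol⁻² s⁻¹, Ea = 40.0 kJ mol⁻¹)
    starting material + partner → uncatalysed product (k = 0.00140 L mol⁻¹ s⁻¹, Ea = 86.0 kJ mol⁻¹)
    (constants at 90 °C)

The main reason gamma ends at 42.7% of target is the step from starting material and partner to uncatalysed product: the same run without that step gives 88.2%. Late in gamma I read τ as the intermediate's time constant: its 15.3% at 25.0 min, fading with τ, comes to 5.45%, and gamma holds 4.80% at 50.0 min. Gamma's neighbour with 0.0038 M of second catalyst has τ near 6.10 min, taking τ as inverse in second catalyst, so I expect gamma's end intermediate to have become target there, about 47.5%. That neighbour gives 48.7%, with 0.0575% intermediate left.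

(The readings were computed with made-up constants; the scatter is artificial.)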